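## Structural features

The target 20 is a diaryl ether of two 2H-chromen-2-one (coumarin) units. Unit A is a 7-hydroxycoumarin carrying the bridging oxygen on C6 (plain locants); unit B is a 6,7-dihydroxycoumarin bound to the same oxygen through C5' (primed locants). There is no stereocentre, so none stand next to each other; the only stereochemical element on the way is the geometry of the acrylate that becomes C3'=C4', which must end cis to the C8a' oxygen for the lactone to close. The fragile groups are the two lactones (opened by base), the C6'/C7' catechol and the C7 phenol (oxidized as phenolates in air), and the electron-rich positions C8 and C8' (open to electrophiles). The real difficulty is the ether bond: the C5' oxygen lies between the substituted carbons C4a' and C6', and its partner C6 sits on an electron-rich ring next to the C7 oxygen, so an Ullmann or SNAr arylation would join two hindered, poorly matched partners. The key step exploits the fact that the oxygens on C6, C7 and C8a of ring A form a 4-aryloxyresorcinol: C7–O and C8a–O can come from an ester and a ketone carbonyl and C6 from the α-carbon of an aryloxy ester, so the benzene ring of unit A can be grown onto a C5'–O–C(sp3) bond made by plain alkylation. With the C5' oxygen locked as the ether, the acrylate on C4a' can lactonize only with the C8a' oxygen.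

## Logic of the disconnections

**20 to 18 and 19.** The C4–C4a bond and the O1–C2 lactone bond of unit A are cut (Pechmann retron). This removes the whole pyranone of unit A and leaves a free resorcinol ring. The forward step must alkenylate C4a and not C8 or C8'. It is therefore placed last, when ring B is already a lactone: a ring B still present as a trimethoxyphenyl acrylic acid would offer a very nucleophilic C8' and an acrylic acid that alkylates resorcinols under acid.

**18 to 16.** The O1'–C2' lactone bond is opened and the three free hydroxyls on C6', C7' and C8a' are returned to methyl ethers. This gives a robust ring B and allows one Lewis-acid operation to unmask and close. The forward step must invert the E-acrylic acid; only the C8a' hydroxyl is ortho to it.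

**16 to 14.** A methoxycarbonyl group is put back on C8 (retro-decarboxylation) and the acrylic acid becomes its methyl ester. The C8 ester is the activating group that ring construction needs; with it, ring A is the aromatic tautomer of a 2-acylcyclohexane-1,3-dione. The forward step must hydrolyse a hindered, hydrogen-bonded ester and decarboxylate without touching the acrylic acid.

**14 to 8 and 11.** The bonds C4a–C5 and C7–C8 are cut, which dissolves the benzene ring of unit A into a four-carbon bis-nucleophile and an acetal–ester bis-electrophile. The diaryl ether becomes an alkyl aryl ether. The forward step needs the acetal carbon to react before the ester carbon and the ring to close before the base finds the acrylate of ring B.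

**8 to 5 and 7.** The O–C(sp3) bond (future C6–O) is cut. The crowded phenol is alkylated, which is easy where arylation is not. The acetal carbon comes in with the electrophile, so no ester enolate is ever formed beside the acrylate. A haloacetate alkylation followed by enolate formylation would place a carbanion five atoms from the acrylate β-carbon and invite 5-exo conjugate addition to a dihydrobenzofuran. The demand is that SN2 displacement at a secondary α-bromo ester outruns elimination.

**7 to 6.** The C–Br and one C–OMe bond are cut; the enol ether supplies both by bromo-methoxylation.

**5 to 3 and 4.** The C=C bond is cut (Wittig retron). The E geometry is wanted here because it keeps the free hydroxyl (future C5' oxygen) from closing the wrong coumarin.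

**3 to 2 to 1.** One O–CH3 bond and then the C–CHO bond are cut. The forward steps rely on the symmetry of 1 and on chelation to select the methoxy group between the formyl group and another methoxy group.

**11 to 10 to 9.** Two O–Si bonds are cut; the diene is the doubly silylated form of the acetoacetate.

## Other disconnections considered

**Alternative 1:** The cut is at O1–C2 and O1'–C2' after both lactone carbonyls are lowered to CH2, leading to the bis-chromene A1. In the forward key step the bis(1-hydroxyallyl) diphenol A2 would be heated with a trace of acid, lose two molecules of water to vinyl ortho-quinone methides, and close both pyrans by oxa-6π electrocyclization.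
- In favour: the closure is pericyclic and regiospecific, both rings form in one operation, and there is no E/Z problem and no electrophilic substitution with a competing site. On mechanistic predictability of the ring closure this alternative is the equal or the better of the chosen plan.
- Against: A2 already contains the diaryl ether, so the hardest bond is left to a hindered arylation. A1 is also two oxidation levels short: two allylic oxidations at C2 and C2' and three demethylations must follow. The ortho-quinone methides are electrophiles that the electron-rich rings could intercept.
- Step economy: worse. Ether formation, double vinyl addition, cyclization, double oxidation and deprotection would exceed the eight linear steps of the chosen route.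

**Alternative 2:** The cut is at C8a'–O1', C4a'–C4', C4'–C3' and O1'–C2' of unit B. In the forward key step fluoride would convert the silyl aryl triflate A4 into the C4a'–C8a' aryne; a formamide would insert with its carbonyl group, and a malonate ester would trap the ortho-quinone methide and lactonize to A3.
- In favour: four bonds and the whole pyranone of unit B form in one step. The C5' aryloxy group polarizes the aryne so that oxygen should add at the remote carbon C8a'. This three-component aryne coupling is an established reaction type, so on precedent the alternative is better than the chosen key step.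
- Against: A4 again presupposes the diaryl ether at the crowded position and needs a long preparation (ether, ortho-silyl group, triflate on a fully substituted ring). A3 carries a superfluous C3' ester that costs a hydrolysis and a decarboxylation. The finished lactone of unit A must survive fluoride and malonate anion.
- Step economy: no better than the chosen route, and structurally it does not solve the ether problem.

**Alternative 3:** The cut is at C8a–O1 and C8a'–O1', each traced back to an aryl C–H bond. In the forward key step the bis-(E)-cinnamic acid A6, with a flavin photocatalyst, visible light and oxygen, would isomerize at both acrylic acids and then undergo oxidative C–O bond formation at each ortho carbon to give A5.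
- In favour: it is biomimetic, and neither ring needs an oxygen at C8a or C8a' beforehand. Ring B then needs only three oxygens, and its ether carbon is ortho to a formyl-derived group that could activate an SNAr ether synthesis. A6 should therefore be reachable in very few steps, and A5 needs only three demethylations. On step economy this alternative is the better plan.
- Against: ring A of A6 has two ortho C–H bonds, so the site of the first C–O bond rests on electronic and steric preference. The oxidative closure must succeed twice on one molecule, the second time beside a light-absorbing coumarin. The electron-rich diaryl ether could itself be photo-oxidized.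
- Comparison: the chosen plan is longer but fixes every oxygen by construction; Alternative 3 is shorter and better precedented on simple substrates, but rests on the regiochemistry of a C–H functionalization.

Key step: step 8

**Remarks on the chemistry**
- The target is achiral. Compounds 7, 8, 12 and 13 are racemic or stereoisomer mixtures whose stereocentres are erased in step 8; the double-bond geometry of 10 and of the ketene acetal of 11 is immaterial.
- The substitution patterns of 8, 11 and 14 were checked atom by atom against 20 and are consistent. The redesign concerns how the acetal carbon enters 8 and the order of the last three operations.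

## Route

Step 1
Reactants: 1 1,2,3,5-tetramethoxybenzene
Product: 2 2,3,4,6-tetramethoxybenzaldehyde
Conditions: POCl3, DMF, 0 → 70 °C; then H2O
Reagents that add atoms: N,N-dimethylformamide CN(C)C=O; water O
Why: Vilsmeier–Haack formylation; the two unsubstituted positions of 1 are equivalent by symmetry and each lies ortho/para to three methoxy groups, so a single aldehyde should form.

Step 2
Reactants: 2 2,3,4,6-tetramethoxybenzaldehyde
Product: 3 2-hydroxy-3,4,6-trimethoxybenzaldehyde
Conditions: BCl3 (1.1 equiv), CH2Cl2, −78 → 0 °C; then H2O
Reagents that add atoms: none
Why: Chelation-controlled ortho-demethylation: BCl3 binds the formyl oxygen and cleaves a neighbouring methoxy group; of the two ortho candidates the one wedged between CHO and another OMe (C2) is twisted out of the ring plane, more basic at oxygen and relieved of strain on cleavage, the preference known for Lewis-acid demethylation of 2,3,4-trioxygenated aryl aldehydes and ketones.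

Step 3
Reactants: 3 2-hydroxy-3,4,6-trimethoxybenzaldehyde; 4 methyl (triphenylphosphoranylidene)acetate
Product: 5 methyl (E)-3-(2-hydroxy-3,4,6-trimethoxyphenyl)prop-2-enoate
Conditions: toluene, 80 °C
Reagents that add atoms: none
Why: Wittig olefination with a stabilized ylide, E-selective and tolerant of the free phenol; staying well below the temperature of thermal E/Z isomerization keeps the hydroxyl (future C5' oxygen) from closing the wrong coumarin.

Step 4
Reactants: 6 methyl (E)-3-methoxyprop-2-enoate
Product: 7 methyl 2-bromo-3,3-dimethoxypropanoate (racemic)
Conditions: NBS, MeOH, 0 °C → rt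
Reagents that add atoms: N-bromosuccinimide O=C1CCC(=O)N1Br; methanol CO
Why: Bromo-alkoxylation of an enol ether: NBS brominates the nucleophilic α-carbon of the push–pull alkene and methanol captures the oxocarbenium ion at C3; the stereocentre forms without control (racemate) and is erased in step 8.

Step 5
Reactants: 5 methyl (E)-3-(2-hydroxy-3,4,6-trimethoxyphenyl)prop-2-enoate; 7 methyl 2-bromo-3,3-dimethoxypropanoate (racemic)
Product: 8 methyl 3,3-dimethoxy-2-{3,5,6-trimethoxy-2-[(E)-3-methoxy-3-oxoprop-1-enyl]phenoxy}propanoate (racemic)
Conditions: Cs2CO3, DMF, 50 °C
Reagents that add atoms: none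
Why: Williamson ether synthesis by SN2 displacement at an α-bromo ester, activated by the adjacent carbonyl group; carbonate deprotonates only the phenol, so no ester enolate arises beside the acrylate and the acetal carbon arrives without a formylation step; the new stereocentre is racemic and disappears on aromatization.

Step 6
Reactants: 9 methyl acetoacetate
Product: 10 methyl 3-(trimethylsilyloxy)but-2-enoate (E/Z mixture)
Conditions: Me3SiCl, Et3N, hexane, rt
Reagents that add atoms: chlorotrimethylsilane C[Si](C)(C)Cl
Why: O-silylation of the enol form of a β-keto ester with a silyl chloride and an amine base (silyl enol ether formation).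

Step 7
Reactants: 10 methyl 3-(trimethylsilyloxy)but-2-enoate (E/Z mixture)
Product: 11 1-methoxy-1,3-bis(trimethylsilyloxy)buta-1,3-diene
Conditions: LiN(iPr)2, THF, −78 °C; then Me3SiCl, −78 °C → rt
Reagents that add atoms: chlorotrimethylsilane C[Si](C)(C)Cl
Why: γ-Deprotonation of the silyl enol ether gives the extended ester dienolate, which is silylated on oxygen to the bis(silyl) dienol ether; it is used freshly because it is moisture-sensitive.

Step 8
Reactants: 8 methyl 3,3-dimethoxy-2-{3,5,6-trimethoxy-2-[(E)-3-methoxy-3-oxoprop-1-enyl]phenoxy}propanoate (racemic); 11 1-methoxy-1,3-bis(trimethylsilyloxy)buta-1,3-diene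
Product: 14 methyl 2,6-dihydroxy-3-{3,5,6-trimethoxy-2-[(E)-3-methoxy-3-oxoprop-1-enyl]phenoxy}benzoate, via open-chain keto diester 12 (not isolated), via cyclohexanedione ester 13 (not isolated)
Conditions: 11 (1.2 equiv), Me3SiOTf (0.2 equiv), CH2Cl2, −78 → −20 °C; then NaOMe (1.5 equiv), MeOH, 0 °C → rt; then HCl (aq.), 50 °C
Reagents that add atoms: none
Why: Proposed new method: Me3SiOTf ionizes the dimethyl acetal of 8 to an oxocarbenium ion at the future C5, and the terminal carbon of 11 (future C4a), the most nucleophilic site of the dienol ether, adds to it in a vinylogous Mukaiyama aldol-type reaction; methanolysis of the silyl groups then gives the δ-methoxy β-keto ester 12. NaOMe deprotonates the carbon between ketone and ester (future C8), which attacks the aryloxy ester carbonyl (future C7) in a 6-exo-trig Dieckmann condensation, so ring A is closed by acyl substitution and the tricarbonyl enolate of 13 is the thermodynamic sink. Acid then eliminates methanol across C4a–C5 and the cyclohexenedione tautomerizes to the 2,6-dihydroxybenzoate 14, with aromatization as the driving force. The closest known reaction type is the Lewis-acid formal (3+3) cyclocondensation of 1,3-bis(silyl enol ethers) with 1,3-dielectrophiles such as β-keto acetals to salicylates, combined with the Dieckmann closure of 3-oxoheptanedioates to 2-acylcyclohexane-1,3-diones; an acetal–ester dielectrophile bearing an α-aryloxy group has not been used in this way. No stereocentre survives: those of 8, 12 and 13 are uncontrolled and are erased on aromatization. The regiochemistry needs the acetal to react before the ester and the terminal diene carbon to react first, which is secured because only the acetal is ionized by the silyl triflate, after which a single six-membered Dieckmann closure is possible. Chemoselectivity against ring B is secured by the substrate and the base stoichiometry: both positions ortho to the aryloxy oxygen are substituted, so the oxocarbenium ion cannot close a benzofuran, and with about one equivalent of methoxide per β-keto ester only that group is deprotonated and not the α-aryloxy C–H, whose anion would add 5-exo to the acrylate or expel methoxide.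

Step 9
Reactants: 14 methyl 2,6-dihydroxy-3-{3,5,6-trimethoxy-2-[(E)-3-methoxy-3-oxoprop-1-enyl]phenoxy}benzoate
Product: 16 (E)-3-[2-(2,4-dihydroxyphenoxy)-3,4,6-trimethoxyphenyl]prop-2-enoic acid, via dicarboxylic acid 15 (not isolated)
Conditions: NaOH (aq.), MeOH, 70 °C, Ar; then HCl (aq.), dioxane, 90 °C
Reagents that add atoms: sodium hydroxide [Na+].[OH-]
Why: Saponification of both methyl esters, then protodecarboxylation of the 2,6-dihydroxybenzoic acid (the aromatic tautomer of a β-keto acid) by ipso protonation in hot aqueous acid; the acrylic acid, the aryl methyl ethers and the diaryl ether are inert, and inert gas protects the resorcinolate from air.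

Step 10
Reactants: 16 (E)-3-[2-(2,4-dihydroxyphenoxy)-3,4,6-trimethoxyphenyl]prop-2-enoic acid
Product: 18 5-(2,4-dihydroxyphenoxy)-6,7-dihydroxy-2H-chromen-2-one, via E-pentahydroxy acid 17 (not isolated)
Conditions: BBr3 (8 equiv), CH2Cl2, −78 °C → rt; then H2O
Reagents that add atoms: none
Why: BBr3 ether cleavage removes the three O-methyl groups in a tandem demethylation–lactonization of the kind known for 2-methoxycinnamic acids: the boron-complexed acrylic acid, pushed by the ortho and para oxygen donors and by reversible HBr addition, rotates about Cα–Cβ and is trapped as the lactone by the only ortho hydroxyl, that on C8a', since the other ortho position carries the ether oxygen; the diaryl ether is not cleaved.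

Step 11
Reactants: 18 5-(2,4-dihydroxyphenoxy)-6,7-dihydroxy-2H-chromen-2-one; 19 ethyl propiolate
Product: 20 6-[(6,7-dihydroxy-2-oxo-2H-chromen-5-yl)oxy]-7-hydroxy-2H-chromen-2-one
Conditions: ZnCl2, dioxane, 100 °C
Reagents that add atoms: none
Why: Pechmann-type condensation of a resorcinol with a propiolate under ZnCl2: C-alkenylation at the position para to one hydroxyl and ortho to the other (future C4a), then lactonization with the C8a hydroxyl; the position between the two hydroxyls (C8) is more hindered and ring B is deactivated by its pyranone, so the 4-aryloxyresorcinol ring should react alone.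

## Compound list

1 | 1,2,3,5-tetramethoxybenzene | COc1cc(OC)c(OC)c(OC)c1 | starting material
2 | 2,3,4,6-tetramethoxybenzaldehyde | COc1cc(OC)c(C=O)c(OC)c1OC | intermediate
3 | 2-hydroxy-3,4,6-trimethoxybenzaldehyde | COc1cc(OC)c(C=O)c(O)c1OC | intermediate
4 | methyl (triphenylphosphoranylidene)acetate | COC(=O)C=P(c1ccccc1)(c1ccccc1)c1ccccc1 | starting material
5 | methyl (E)-3-(2-hydroxy-3,4,6-trimethoxyphenyl)prop-2-enoate | COC(=O)/C=C/c1c(O)c(OC)c(OC)cc1OC | intermediate
6 | methyl (E)-3-methoxyprop-2-enoate | CO/C=C/C(=O)OC | starting material
7 | methyl 2-bromo-3,3-dimethoxypropanoate (racemic) | COC(OC)C(Br)C(=O)OC | intermediate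
8 | methyl 3,3-dimethoxy-2-{3,5,6-trimethoxy-2-[(E)-3-methoxy-3-oxoprop-1-enyl]phenoxy}propanoate (racemic) | COC(OC)C(Oc1c(/C=C/C(=O)OC)c(OC)cc(OC)c1OC)C(=O)OC | intermediate
9 | methyl acetoacetate | COC(=O)CC(C)=O | starting material
10 | methyl 3-(trimethylsilyloxy)but-2-enoate (E/Z mixture) | COC(=O)C=C(C)O[Si](C)(C)C | intermediate
11 | 1-methoxy-1,3-bis(trimethylsilyloxy)buta-1,3-diene (ketene acetal geometry immaterial) | COC(O[Si](C)(C)C)=CC(=C)O[Si](C)(C)C | intermediate
12 | dimethyl 3-methoxy-5-oxo-2-{3,5,6-trimethoxy-2-[(E)-3-methoxy-3-oxoprop-1-enyl]phenoxy}heptanedioate (diastereomer mixture, formed in the flask) | COC(=O)CC(=O)CC(OC)C(Oc1c(/C=C/C(=O)OC)c(OC)cc(OC)c1OC)C(=O)OC | intermediate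
13 | methyl 4-methoxy-2,6-dioxo-3-{3,5,6-trimethoxy-2-[(E)-3-methoxy-3-oxoprop-1-enyl]phenoxy}cyclohexane-1-carboxylate (stereoisomer mixture, drawn as the triketo tautomer, formed in the flask) | COC(=O)C1C(=O)CC(OC)C(Oc2c(/C=C/C(=O)OC)c(OC)cc(OC)c2OC)C1=O | intermediate
14 | methyl 2,6-dihydroxy-3-{3,5,6-trimethoxy-2-[(E)-3-methoxy-3-oxoprop-1-enyl]phenoxy}benzoate | COC(=O)c1c(O)ccc(Oc2c(/C=C/C(=O)OC)c(OC)cc(OC)c2OC)c1O | intermediate
15 | 3-{2-[(E)-2-carboxyethenyl]-3,5,6-trimethoxyphenoxy}-2,6-dihydroxybenzoic acid (formed in the flask) | OC(=O)/C=C/c1c(OC)cc(OC)c(OC)c1Oc1ccc(O)c(C(=O)O)c1O | intermediate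
16 | (E)-3-[2-(2,4-dihydroxyphenoxy)-3,4,6-trimethoxyphenyl]prop-2-enoic acid | OC(=O)/C=C/c1c(OC)cc(OC)c(OC)c1Oc1ccc(O)cc1O | intermediate
17 | (E)-3-[2-(2,4-dihydroxyphenoxy)-3,4,6-trihydroxyphenyl]prop-2-enoic acid (formed in the flask) | OC(=O)/C=C/c1c(O)cc(O)c(O)c1Oc1ccc(O)cc1O | intermediate
18 | 5-(2,4-dihydroxyphenoxy)-6,7-dihydroxy-2H-chromen-2-one | Oc1ccc(Oc2c(O)c(O)cc3oc(=O)ccc23)c(O)c1 | intermediate
19 | ethyl propiolate | CCOC(=O)C#C | starting material
20 | 6-[(6,7-dihydroxy-2-oxo-2H-chromen-5-yl)oxy]-7-hydroxy-2H-chromen-2-one | O=c1ccc2cc(Oc3c(O)c(O)cc4oc(=O)ccc34)c(O)cc2o1 | target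

## Step count and least certain steps

Total step count: 11. Longest linear sequence: 8 steps (steps 1, 2, 3, 5, 8, 9, 10 and 11).

**Step 8 (key step, the one step beyond known chemistry).** The most likely failure is in the base stage: if the α-aryloxy C–H of 12 is deprotonated before the Dieckmann closure, the carbanion can add 5-exo to the acrylate of ring B or expel the β-methoxy group, and the ring does not close. A second weak point is slow ionization of an acetal whose neighbouring carbon carries both an ester and an aryloxy group.

The fallback uses known chemistry, sets out from 5 and returns at 18, with ring A attached as a finished benzene ring. The phenoxide of 5 (K2CO3, DMF, 100 °C) would displace fluoride from 4-fluoro-3-methoxybenzaldehyde in an SNAr reaction activated by the para formyl group, giving methyl (E)-3-[2-(4-formyl-2-methoxyphenoxy)-3,4,6-trimethoxyphenyl]prop-2-enoate F1. Baeyer–Villiger oxidation with mCPBA in CH2Cl2 would give the aryl formate methyl (E)-3-{2-[4-(formyloxy)-2-methoxyphenoxy]-3,4,6-trimethoxyphenyl}prop-2-enoate F2, cleaved without isolation by K2CO3 in MeOH to methyl (E)-3-[2-(4-hydroxy-2-methoxyphenoxy)-3,4,6-trimethoxyphenyl]prop-2-enoate F3. BBr3 under the conditions of step 10 would then remove all four O-methyl groups and close the lactone to 18, and step 11 would finish. This path gives up alkylating rather than arylating the crowded oxygen, so the SNAr step would be slow.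

**Step 5.** The most likely failure is slow SN2 displacement at the secondary carbon of 7, which is flanked by the acetal and attacked by a phenoxide with two ortho substituents, so that base-induced loss of methanol from 7 overtakes etherification.

The fallback sets out from 5 and returns at 8. Alkylation with methyl bromoacetate (K2CO3, acetone, reflux), a primary and unhindered electrophile, would give methyl (E)-3-[2-(2-methoxy-2-oxoethoxy)-3,4,6-trimethoxyphenyl]prop-2-enoate F4. Soft enolization of F4 with TiCl4 and i-Pr2NEt in CH2Cl2 at −20 °C in the presence of trimethyl orthoformate would let the titanium enolate capture the dimethoxycarbenium ion and give 8 directly. The titanium enolate is far less basic than an alkali enolate and is trapped at low temperature, which is the safeguard against conjugate addition to the acrylate.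

**Step 10.** The most likely failure is incomplete geometric inversion of the acrylic acid, so that demethylation stops at 17; slow cleavage of the hindered C6' methyl ether is a second possibility.

The fallback separates the two events and changes the means of isomerization from Lewis acid to light. It sets out from 17, isolated after the aqueous quench, and returns at 18: irradiation of a dilute, degassed solution of 17 in MeCN–water at 365 nm would convert the E acid to the Z acid, which lactonizes spontaneously. No new compound is involved.

**Step 11.** The most likely failure is loss of site selectivity, with the propiolate attacking C8 of ring A or C8' of ring B or adding to the catechol oxygens, together with degradation of the tetraphenol under hot Lewis acid.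

The fallback replaces the one-step condensation by formylation and olefination, sets out from 18 and returns at 20. Vilsmeier–Haack formylation (POCl3, DMF, MeCN, 0 °C → rt; then H2O), which is reliable para to one resorcinol hydroxyl, would give 5-[(6,7-dihydroxy-2-oxo-2H-chromen-5-yl)oxy]-2,4-dihydroxybenzaldehyde F5. Heating F5 with 4 in N,N-diethylaniline at 200 °C would give methyl (E)-3-{5-[(6,7-dihydroxy-2-oxo-2H-chromen-5-yl)oxy]-2,4-dihydroxyphenyl}prop-2-enoate F6, which at that temperature isomerizes and lactonizes with loss of methanol to 20.

## Further compounds

F1 | step 8 | methyl (E)-3-[2-(4-formyl-2-methoxyphenoxy)-3,4,6-trimethoxyphenyl]prop-2-enoate | COC(=O)/C=C/c1c(OC)cc(OC)c(OC)c1Oc1ccc(C=O)cc1OC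
F2 | step 8 | methyl (E)-3-{2-[4-(formyloxy)-2-methoxyphenoxy]-3,4,6-trimethoxyphenyl}prop-2-enoate | COC(=O)/C=C/c1c(OC)cc(OC)c(OC)c1Oc1ccc(OC=O)cc1OC
F3 | step 8 | methyl (E)-3-[2-(4-hydroxy-2-methoxyphenoxy)-3,4,6-trimethoxyphenyl]prop-2-enoate | COC(=O)/C=C/c1c(OC)cc(OC)c(OC)c1Oc1ccc(O)cc1OC
F4 | step 5 | methyl (E)-3-[2-(2-methoxy-2-oxoethoxy)-3,4,6-trimethoxyphenyl]prop-2-enoate | COC(=O)COc1c(/C=C/C(=O)OC)c(OC)cc(OC)c1OC
F0 | step 10 | none | none
F5 | step 11 | 5-[(6,7-dihydroxy-2-oxo-2H-chromen-5-yl)oxy]-2,4-dihydroxybenzaldehyde | O=Cc1cc(Oc2c(O)c(O)cc3oc(=O)ccc23)c(O)cc1O
F6 | step 11 | methyl (E)-3-{5-[(6,7-dihydroxy-2-oxo-2H-chromen-5-yl)oxy]-2,4-dihydroxyphenyl}prop-2-enoate | COC(=O)/C=C/c1cc(Oc2c(O)c(O)cc3oc(=O)ccc23)c(O)cc1O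
A1 | alternative 1 | 6-[(6,7-dimethoxy-2H-chromen-5-yl)oxy]-7-methoxy-2H-chromene | COc1cc2OCC=Cc2cc1Oc1c(OC)c(OC)cc2OCC=Cc12
A2 | alternative 1 | 2-(1-hydroxyprop-2-enyl)-3-[4-hydroxy-5-(1-hydroxyprop-2-enyl)-2-methoxyphenoxy]-4,5-dimethoxyphenol (mixture of diastereomers) | COc1cc(O)c(C(O)C=C)cc1Oc1c(OC)c(OC)cc(O)c1C(O)C=C
A3 | alternative 2 | methyl 6,7-dimethoxy-5-[(7-methoxy-2-oxo-2H-chromen-6-yl)oxy]-2-oxo-2H-chromene-3-carboxylate | COC(=O)c1cc2c(Oc3cc4ccc(=O)oc4cc3OC)c(OC)c(OC)cc2oc1=O
A4 | alternative 2 | 3,4-dimethoxy-2-[(7-methoxy-2-oxo-2H-chromen-6-yl)oxy]-6-(trimethylsilyl)phenyl trifluoromethanesulfonate | COc1cc2oc(=O)ccc2cc1Oc1c(OC)c(OC)cc([Si](C)(C)C)c1OS(=O)(=O)C(F)(F)F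
A5 | alternative 3 | 6-[(6,7-dimethoxy-2-oxo-2H-chromen-5-yl)oxy]-7-methoxy-2H-chromen-2-one | COc1cc2oc(=O)ccc2cc1Oc1c(OC)c(OC)cc2oc(=O)ccc12
A6 | alternative 3 | (E)-3-{2-[5-((E)-2-carboxyethenyl)-2-methoxyphenoxy]-3,4-dimethoxyphenyl}prop-2-enoic acid | COc1ccc(/C=C/C(=O)O)cc1Oc1c(OC)c(OC)ccc1/C=C/C(=O)O
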